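**Plan**
1. Germacrane numbering: ring C1–C10 with C1 the epoxide CH, C4 carrying the formyl carbon C15, C5 the alkene CH, C6 the lactone CH–O, C8 the CH–OAc and C10 the epoxide carbon carrying C14H2OAc; the arm C11(=C13H2)–C12(=O) sits on C7.
2. Retrosynthesis: C12=O and C15=O are taken back to CH2 (a 3-methylenetetrahydrofuran) and CH2OPMB, the acetates to silyl ethers, and the trans-epoxide to the ring-cis C1=C10 alkene. In that alkene C1 is a CH2 and C10 a CH bearing C14, so both can stand α to one SO2; the C1–C10 bond is therefore cut by inserting SO2, giving an eleven-membered cyclic sulfone.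
3. Further cuts: S–C1 (thiolate alkylation), C3–C4 (B-alkyl Suzuki), O–C12 (ether closure), C5–C6 (acetylide on a Weinreb amide), C7–C8 (Evans aldol).
4. Forward: C7–C8 aldol, ynone, C6 carbinol, vinyl iodide, methylenetetrahydrofuran (ring 1), C1–C3 arm, eleven-membered sulfide and sulfone (ring 2), contraction to the ten-membered carbocycle, epoxide (ring 3), then lactone and aldehyde oxidation.
5. Stereochemistry: C7 and C8 from the (R)-4-benzyloxazolidinone aldol, C6 from (S,S)-Ru transfer hydrogenation, C4=C5 geometry from trans-hydroalumination/iodination, C1=C10 geometry from the contraction, C1/C10 from Sharpless epoxidation with D-(−)-diethyl tartrate.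

Key step: step 19

Remark: germacrane locants are used in the names. The C10 centre carried from the (S)-acetonide 1 is a spectator that step 19 erases; it is kept defined only so that single diastereomers are handled.

Step 1
Reactants: 1 (S)-2-(2,2-dimethyl-1,3-dioxolan-4-yl)ethanol
Product: 2 (S)-2-(2,2-dimethyl-1,3-dioxolan-4-yl)acetaldehyde
Conditions: PhI(OAc)2, TEMPO (cat.), CH2Cl2, rt
Reagents that add atoms: none
Why: TEMPO/PhI(OAc)2 oxidation (oxoammonium mechanism) stops at the aldehyde under neutral conditions that leave the acetonide and the C10 centre untouched.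

Step 2
Reactants: 3 (R)-4-benzyloxazolidin-2-one; 4 3-methylbut-2-enoyl chloride
Product: 5 (R)-4-benzyl-3-(3-methylbut-2-enoyl)oxazolidin-2-one
Conditions: n-BuLi, THF, −78 °C; then 4, −78 → 0 °C
Reagents that add atoms: none
Why: N-acylation of the lithiated oxazolidinone with an acid chloride is the standard entry to Evans imides.

Step 3
Reactants: 5 (R)-4-benzyl-3-(3-methylbut-2-enoyl)oxazolidin-2-one; 2 (S)-2-(2,2-dimethyl-1,3-dioxolan-4-yl)acetaldehyde
Product: 7 (4R)-4-benzyl-3-[(2R,3S)-4-[(4S)-2,2-dimethyl-1,3-dioxolan-4-yl]-3-hydroxy-2-(prop-1-en-2-yl)butanoyl]oxazolidin-2-one, via boron dienolate 6 (not isolated)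
Conditions: Bu2BOTf, Et3N, CH2Cl2, −78 → 0 °C; then 2, −78 → 0 °C; pH 7 buffer/MeOH/H2O2 work-up
Reagents that add atoms: none
Why: Evans syn-aldol in its deconjugative form: soft enolisation removes a γ-proton to give the Z(O) dienolate, which reacts at its α-carbon (C7) through a chair Zimmerman–Traxler transition state on the face away from the benzyl group, setting C7 and C8 syn under auxiliary control.

Step 4
Reactants: 7 aldol imide
Product: 8 (2R,3S)-4-[(4S)-2,2-dimethyl-1,3-dioxolan-4-yl]-3-hydroxy-N-methoxy-N-methyl-2-(prop-1-en-2-yl)butanamide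
Conditions: MeNHOMe, AlMe3, CH2Cl2/THF, 0 °C; Rochelle-salt work-up
Reagents that add atoms: N,O-dimethylhydroxylamine, CNOC
Why: Weinreb transamination with the aluminium amide is assisted by the free C8 hydroxyl, attacks only the exocyclic carbonyl and releases the auxiliary without touching C7.

Step 5
Reactants: 8 β-hydroxy Weinreb amide
Product: 9 (2R,3S)-3-[(tert-butyldimethylsilyl)oxy]-4-[(4S)-2,2-dimethyl-1,3-dioxolan-4-yl]-N-methoxy-N-methyl-2-(prop-1-en-2-yl)butanamide
Conditions: TBSOTf, 2,6-lutidine, CH2Cl2, −78 → 0 °C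
Reagents that add atoms: tert-butyldimethylsilyl trifluoromethanesulfonate, CC(C)(C)[Si](C)(C)OS(=O)(=O)C(F)(F)F
Why: Silyl triflate/lutidine silylation protects the hindered secondary C8 hydroxyl so that only O6 can later close the ether ring.

Step 6
Reactants: 10 prop-2-yn-1-ol; 11 4-methoxybenzyl chloride
Product: 12 1-methoxy-4-[(prop-2-yn-1-yloxy)methyl]benzene
Conditions: NaH, Bu4NI (cat.), THF/DMF, 0 °C → rt
Reagents that add atoms: none
Why: Williamson ether synthesis supplies C4, C5 and C15 with the C15 oxygen already protected as its PMB ether.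

Step 7
Reactants: 9 silylated Weinreb amide; 12 PMB propargyl ether
Product: 14 (5R,6S)-6-[(tert-butyldimethylsilyl)oxy]-7-[(4S)-2,2-dimethyl-1,3-dioxolan-4-yl]-1-[(4-methoxybenzyl)oxy]-5-(prop-1-en-2-yl)hept-2-yn-4-one, via lithium acetylide 13 (not isolated)
Conditions: 12, n-BuLi, THF, −78 °C; then 9, −78 → −20 °C; AcOH quench at −78 °C
Reagents that add atoms: none
Why: Weinreb ketone synthesis: the acetylide adds once to give a chelated tetrahedral intermediate that collapses to the ynone only on the cold acidic quench, which also prevents conjugate addition of the released amine and epimerisation at C7.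

Step 8
Reactants: 14 ynone
Product: 15 (4S,5S,6S)-6-[(tert-butyldimethylsilyl)oxy]-7-[(4S)-2,2-dimethyl-1,3-dioxolan-4-yl]-1-[(4-methoxybenzyl)oxy]-5-(prop-1-en-2-yl)hept-2-yn-4-ol
Conditions: Ru[(S,S)-TsNCH(Ph)CH(Ph)NH](η6-p-cymene) (2 mol %), i-PrOH, rt
Reagents that add atoms: none
Why: Noyori asymmetric transfer hydrogenation of an α,β-acetylenic ketone: the (S,S)-catalyst holds the alkynyl group in its CH/π pocket and gives the (S)-propargylic alcohol (C6) under catalyst control, and the base-free conditions do not epimerise C7.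

Step 9
Reactants: 15 propargylic alcohol
Product: 17 (2Z,4S,5S,6S)-6-[(tert-butyldimethylsilyl)oxy]-7-[(4S)-2,2-dimethyl-1,3-dioxolan-4-yl]-2-iodo-1-[(4-methoxybenzyl)oxy]-5-(prop-1-en-2-yl)hept-2-en-4-ol, via vinylalanate 16 (not isolated)
Conditions: NaAlH2(OCH2CH2OCH3)2, THF, 0 °C; then I2, THF, −78 → 0 °C
Reagents that add atoms: iodine, II
Why: Hydroxyl-directed trans-hydroalumination puts hydrogen on C5 and aluminium on C4 cis to C6 in a five-membered alanate (kept at 0 °C to avoid allene-forming loss of the PMB-oxy group), and iodinolysis with retention gives the (Z)-vinyl iodide that fixes the C4=C5 geometry.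

Step 10
Reactants: 17 iodo allylic alcohol
Product: 18 (2Z,4S,5S,6S)-6-[(tert-butyldimethylsilyl)oxy]-5-(3-chloroprop-1-en-2-yl)-7-[(4S)-2,2-dimethyl-1,3-dioxolan-4-yl]-2-iodo-1-[(4-methoxybenzyl)oxy]hept-2-en-4-ol
Conditions: Ca(OCl)2, CO2 (dry ice), CH2Cl2/H2O, 0 °C
Reagents that add atoms: calcium hypochlorite, [Ca+2].[O-]Cl.[O-]Cl
Why: Ene-type allylic chlorination of an isopropenyl group by hypochlorous acid puts chlorine on the terminal carbon and takes the proton from the methyl group, and the isopropenyl group is the only electron-rich alkene because the iodoalkene is deactivated.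

Step 11
Reactants: 18 allylic chloride
Product: 19 (2S,3S)-3-[(1S)-1-[(tert-butyldimethylsilyl)oxy]-2-[(4S)-2,2-dimethyl-1,3-dioxolan-4-yl]ethyl]-2-[(1Z)-2-iodo-3-[(4-methoxybenzyl)oxy]prop-1-en-1-yl]-4-methylideneoxolane
Conditions: NaH, THF, 0 °C
Reagents that add atoms: none
Why: Intramolecular Williamson etherification (5-exo-tet on a primary allylic chloride) closes ring 1 far faster than the C8 silyl group could migrate to O6, and since neither C6 nor C7 is touched the ring is 2,3-trans.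

Step 12
Reactants: 19 iodoalkenyl methylenetetrahydrofuran; 20 prop-2-en-1-ol
Product: 22 (4E)-5-[(2R,3S)-3-[(1S)-1-[(tert-butyldimethylsilyl)oxy]-2-[(4S)-2,2-dimethyl-1,3-dioxolan-4-yl]ethyl]-4-methylideneoxolan-2-yl]-4-{[(4-methoxybenzyl)oxy]methyl}pent-4-en-1-ol, via alkylborane 21 (not isolated)
Conditions: 20, 9-BBN (2.2 equiv per 20), THF, 0 °C → rt; then aq. Cs2CO3, 19, Pd(dppf)Cl2 (5 mol %), AsPh3, DMF, rt
Reagents that add atoms: none
Why: B-alkyl Suzuki–Miyaura coupling: O-borylation and anti-Markovnikov hydroboration of allyl alcohol give the alkylborane, which couples with the vinyl iodide on zerovalent palladium with retention, so C3 ends cis to C6 and C15 trans.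

Step 13
Reactants: 22 primary alcohol
Product: 23 (2R,3S)-2-[(1E)-5-chloro-2-{[(4-methoxybenzyl)oxy]methyl}pent-1-en-1-yl]-3-[(1S)-1-[(tert-butyldimethylsilyl)oxy]-2-[(4S)-2,2-dimethyl-1,3-dioxolan-4-yl]ethyl]-4-methylideneoxolane
Conditions: PPh3, N-chlorosuccinimide, CH2Cl2, 0 °C → rt
Reagents that add atoms: N-chlorosuccinimide, ClN1C(=O)CCC1=O
Why: Appel-type chlorination of the only free hydroxyl turns C1 into a primary chloride that is inert to the next three steps.

Step 14
Reactants: 23 chloro acetonide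
Product: 24 (2S,4S)-4-[(tert-butyldimethylsilyl)oxy]-4-[(2R,3S)-2-[(1E)-5-chloro-2-{[(4-methoxybenzyl)oxy]methyl}pent-1-en-1-yl]-4-methylideneoxolan-3-yl]butane-1,2-diol
Conditions: PPTS, MeOH, rt
Reagents that add atoms: none
Why: Acid-catalysed transacetalisation removes the terminal acetonide while the secondary TBS ether, the PMB ether and the cyclic allylic ether survive pyridinium tosylate.

Step 15
Reactants: 24 diol
Product: 25 (2S,4S)-1,4-bis[(tert-butyldimethylsilyl)oxy]-4-[(2R,3S)-2-[(1E)-5-chloro-2-{[(4-methoxybenzyl)oxy]methyl}pent-1-en-1-yl]-4-methylideneoxolan-3-yl]butan-2-ol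
Conditions: TBSCl (1.05 equiv), imidazole, CH2Cl2, 0 °C
Reagents that add atoms: tert-butyldimethylsilyl chloride, CC(C)(C)[Si](C)(C)Cl
Why: The primary C14 hydroxyl of the 1,2-diol is silylated selectively on steric grounds, leaving the C10 hydroxyl free.

Step 16
Reactants: 25 secondary alcohol
Product: 26 S-[(2R,4S)-1,4-bis[(tert-butyldimethylsilyl)oxy]-4-[(2R,3S)-2-[(1E)-5-chloro-2-{[(4-methoxybenzyl)oxy]methyl}pent-1-en-1-yl]-4-methylideneoxolan-3-yl]butan-2-yl] ethanethioate
Conditions: PPh3, DIAD, THF, 0 °C; then 25 and AcSH, 0 °C → rt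
Reagents that add atoms: thioacetic acid, CC(=O)S
Why: Mitsunobu thioesterification puts sulfur on C10 with inversion, and the primary chloride is not attacked by the thioacetate ion pair at this temperature.

Step 17
Reactants: 26 chloro thioacetate
Product: 28 eleven-membered cyclic sulfide (S between C1 and C10; 4E ring-cis; 6R,7S,8S,10R; 8-OTBS; 14-OTBS; 15-OPMB; 3-methylenetetrahydrofuran fused at C6–C7), via cesium thiolate 27 (not isolated)
Conditions: Cs2CO3, NaI (cat.), degassed MeOH/DMF, 50 °C, slow addition to a final 1 mM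
Reagents that add atoms: none
Why: Methanolysis of the thioester frees the cesium thiolate, which closes ring 2 by SN2 at the primary carbon C1 (cesium-thiolate macrocyclisation under high dilution), the cis C4=C5 alkene and the ring fusion holding the two ends on the same side.

Step 18
Reactants: 28 cyclic sulfide
Product: 29 eleven-membered cyclic sulfone (1,1-dioxide of 28; 6R,7S,8S,10R)
Conditions: (NH4)6Mo7O24·4H2O (cat.), 30% H2O2, EtOH, 0 °C → rt
Reagents that add atoms: hydrogen peroxide, OO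
Why: Molybdate-catalysed peroxide oxidation takes the sulfide to the sulfone and is selective for sulfur over the two alkenes, both of which carry deactivating allylic oxygens.

Step 19
Reactants: 29 eleven-membered cyclic sulfone
Product: 32 (1(10)E,4E,6R,7S,8S)-8,14-bis[(tert-butyldimethylsilyl)oxy]-15-[(4-methoxybenzyl)oxy]-6,12-epoxygermacra-1(10),4,11(13)-triene (both ring alkenes ring-cis), via bromo sulfone 30 (not isolated), via episulfone 31 (not isolated)
Conditions: KOH/Al2O3, CBr2F2, t-BuOH/CH2Cl2, 0 °C → rt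
Reagents that add atoms: none
Why: Hydroxide on alumina removes an α-proton of the sulfone, the carbanion takes bromine from CBr2F2 (drawn at C1; bromination at C10 leads to the same episulfone), and a second deprotonation at the other α-carbon is followed by 1,3-displacement of bromide and cheletropic loss of SO2. This is the Ramberg–Bäcklund reaction in its in situ halogenation form, known for cyclic sulfones including medium rings and trisubstituted alkenes. The only ring closed is the thiirane dioxide (3-exo-tet) inside the eleven-membered ring, so after extrusion the ten-membered carbocycle arises by contraction with C1–C10 as the new skeletal bond. No stereocentre is made and the C10 centre is destroyed. The step needs the ring-cis C1=C10 geometry (C2 cis to C9), which should follow from the cis-fused episulfone favoured under hydroxide conditions and from the strain of a trans double bond in a ten-membered ring, and it needs chemoselectivity, which the substrate secures because the sulfonyl α-hydrogens are its only acidic ones and the silyl, PMB and cyclic allylic ethers are inert to KOH. The competing path is β-elimination of the C14 silyloxy group from the C10 carbanion, which fast bromine transfer and ring closure should hold back as they do in β-alkoxy (glycosyl) sulfones.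

Step 20
Reactants: 32 bis-silyl triene
Product: 33 (1(10)E,4E,6R,7R,8S)-15-[(4-methoxybenzyl)oxy]-6,12-epoxygermacra-1(10),4,11(13)-triene-8,14-diol
Conditions: Bu4NF, THF, 0 °C → rt
Reagents that add atoms: none
Why: Fluoride cleaves both silyl ethers and leaves the PMB ether, so C14–OH is the only free allylic hydroxyl.

Step 21
Reactants: 33 diol
Product: 34 (4E,1R,6R,7R,8S,10R)-1,10:6,12-diepoxy-15-[(4-methoxybenzyl)oxy]germacra-4,11(13)-diene-8,14-diol
Conditions: Ti(OiPr)4 (20 mol %), D-(−)-diethyl tartrate (24 mol %), t-BuOOH, 4 Å molecular sieves, CH2Cl2, −20 °C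
Reagents that add atoms: tert-butyl hydroperoxide, CC(C)(C)OO
Why: Sharpless asymmetric epoxidation of the C14 allylic alcohol: D-(−)-tartrate delivers oxygen to the face that gives (1R,10R), syn addition to the alkene keeps C2 trans to C14, the C4=C5 alkene has no free allylic hydroxyl and the homoallylic C8–OH reacts far more slowly.

Step 22
Reactants: 34 epoxy diol
Product: 35 (4E,1R,6R,7R,8S,10R)-8,14-diacetoxy-1,10:6,12-diepoxy-15-[(4-methoxybenzyl)oxy]germacra-4,11(13)-diene
Conditions: Ac2O, pyridine, DMAP (cat.), CH2Cl2, 0 °C → rt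
Reagents that add atoms: acetic anhydride, CC(=O)OC(C)=O
Why: DMAP-catalysed acylation esterifies the primary C14 and secondary C8 hydroxyls and does not open the epoxide.

Step 23
Reactants: 35 PMB ether
Product: 36 (4E,1R,6R,7R,8S,10R)-8,14-diacetoxy-1,10:6,12-diepoxygermacra-4,11(13)-dien-15-ol
Conditions: DDQ, CH2Cl2/pH 7 buffer, 0 °C
Reagents that add atoms: none
Why: Oxidative PMB cleavage by DDQ in buffered wet CH2Cl2 frees the C15 alcohol without acid or base, so the epoxide and acetates survive; any onward oxidation to the enal only anticipates step 24.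

Step 24
Reactants: 36 allylic alcohol
Product: 38 (4E,1R,6R,7R,8S,10R)-8,14-diacetoxy-1,10-epoxy-15-oxogermacra-4,11(13)-dien-12,6-olide (CNP0211286.1), via enal 37 (not isolated)
Conditions: CrO3·2C5H5N (made from CrO3 and pyridine, large excess), CH2Cl2, rt
Reagents that add atoms: chromium trioxide, O=[Cr](=O)=O
Why: Collins oxidation first turns the primary allylic alcohol into the enal, which deactivates C4=C5 and its allylic positions, and the excess reagent then performs the known allylic oxidation of a 3-methylenetetrahydrofuran at the allylic, α-oxy C12 methylene to give the α-methylene-γ-butyrolactone.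

**Compound list**
1 | (S)-2-(2,2-dimethyl-1,3-dioxolan-4-yl)ethanol | OCC[C@H]1COC(C)(C)O1 | starting material
2 | (S)-2-(2,2-dimethyl-1,3-dioxolan-4-yl)acetaldehyde | O=CC[C@H]1COC(C)(C)O1 | intermediate
3 | (R)-4-benzyloxazolidin-2-one | O=C1N[C@H](Cc2ccccc2)CO1 | starting material
4 | 3-methylbut-2-enoyl chloride | CC(C)=CC(=O)Cl | starting material
5 | (R)-4-benzyl-3-(3-methylbut-2-enoyl)oxazolidin-2-one | CC(C)=CC(=O)N1[C@H](Cc2ccccc2)COC1=O | intermediate
6 | dibutylboron Z(O)-dienolate of 5 (not isolated) | C=C(C)/C=C(\OB(CCCC)CCCC)N1[C@H](Cc2ccccc2)COC1=O | intermediate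
7 | (4R)-4-benzyl-3-[(2R,3S)-4-[(4S)-2,2-dimethyl-1,3-dioxolan-4-yl]-3-hydroxy-2-(prop-1-en-2-yl)butanoyl]oxazolidin-2-one | O=C([C@H](C(C)=C)[C@@H](O)C[C@H]1COC(C)(C)O1)N1[C@H](Cc2ccccc2)COC1=O | intermediate
8 | (2R,3S)-4-[(4S)-2,2-dimethyl-1,3-dioxolan-4-yl]-3-hydroxy-N-methoxy-N-methyl-2-(prop-1-en-2-yl)butanamide | CON(C)C(=O)[C@H](C(C)=C)[C@@H](O)C[C@H]1COC(C)(C)O1 | intermediate
9 | (2R,3S)-3-[(tert-butyldimethylsilyl)oxy]-4-[(4S)-2,2-dimethyl-1,3-dioxolan-4-yl]-N-methoxy-N-methyl-2-(prop-1-en-2-yl)butanamide | CON(C)C(=O)[C@H](C(C)=C)[C@@H](O[Si](C)(C)C(C)(C)C)C[C@H]1COC(C)(C)O1 | intermediate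
10 | prop-2-yn-1-ol | C#CCO | starting material
11 | 4-methoxybenzyl chloride | COc1ccc(CCl)cc1 | starting material
12 | 1-methoxy-4-[(prop-2-yn-1-yloxy)methyl]benzene | C#CCOCc1ccc(OC)cc1 | intermediate
13 | lithium acetylide of 12 (not isolated) | [Li]C#CCOCc1ccc(OC)cc1 | intermediate
14 | (5R,6S)-6-[(tert-butyldimethylsilyl)oxy]-7-[(4S)-2,2-dimethyl-1,3-dioxolan-4-yl]-1-[(4-methoxybenzyl)oxy]-5-(prop-1-en-2-yl)hept-2-yn-4-one | O=C(C#CCOCc1ccc(OC)cc1)[C@H](C(C)=C)[C@@H](O[Si](C)(C)C(C)(C)C)C[C@H]1COC(C)(C)O1 | intermediate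
15 | (4S,5S,6S)-6-[(tert-butyldimethylsilyl)oxy]-7-[(4S)-2,2-dimethyl-1,3-dioxolan-4-yl]-1-[(4-methoxybenzyl)oxy]-5-(prop-1-en-2-yl)hept-2-yn-4-ol | O[C@H](C#CCOCc1ccc(OC)cc1)[C@H](C(C)=C)[C@@H](O[Si](C)(C)C(C)(C)C)C[C@H]1COC(C)(C)O1 | intermediate
16 | sodium cyclic vinylalanate from 15, Al on C4 and O6, bis(2-methoxyethoxy) (not isolated) | [Na+].COCCO[Al-]1(OCCOC)O[C@@H]([C@H](C(C)=C)[C@@H](O[Si](C)(C)C(C)(C)C)C[C@H]2COC(C)(C)O2)C=C1COCc1ccc(OC)cc1 | intermediate
17 | (2Z,4S,5S,6S)-6-[(tert-butyldimethylsilyl)oxy]-7-[(4S)-2,2-dimethyl-1,3-dioxolan-4-yl]-2-iodo-1-[(4-methoxybenzyl)oxy]-5-(prop-1-en-2-yl)hept-2-en-4-ol | O[C@H](/C=C(\I)COCc1ccc(OC)cc1)[C@H](C(C)=C)[C@@H](O[Si](C)(C)C(C)(C)C)C[C@H]1COC(C)(C)O1 | intermediate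
18 | (2Z,4S,5S,6S)-6-[(tert-butyldimethylsilyl)oxy]-5-(3-chloroprop-1-en-2-yl)-7-[(4S)-2,2-dimethyl-1,3-dioxolan-4-yl]-2-iodo-1-[(4-methoxybenzyl)oxy]hept-2-en-4-ol | O[C@H](/C=C(\I)COCc1ccc(OC)cc1)[C@H](C(=C)CCl)[C@@H](O[Si](C)(C)C(C)(C)C)C[C@H]1COC(C)(C)O1 | intermediate
19 | (2S,3S)-3-[(1S)-1-[(tert-butyldimethylsilyl)oxy]-2-[(4S)-2,2-dimethyl-1,3-dioxolan-4-yl]ethyl]-2-[(1Z)-2-iodo-3-[(4-methoxybenzyl)oxy]prop-1-en-1-yl]-4-methylideneoxolane | C=C1CO[C@H](/C=C(\I)COCc2ccc(OC)cc2)[C@H]1[C@@H](O[Si](C)(C)C(C)(C)C)C[C@H]1COC(C)(C)O1 | intermediate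
20 | prop-2-en-1-ol | C=CCO | starting material
21 | 9-[3-(9-borabicyclo[3.3.1]nonan-9-yloxy)propyl]-9-borabicyclo[3.3.1]nonane (not isolated) | B1(OCCCB2C3CCCC2CCC3)C2CCCC1CCC2 | intermediate
22 | (4E)-5-[(2R,3S)-3-[(1S)-1-[(tert-butyldimethylsilyl)oxy]-2-[(4S)-2,2-dimethyl-1,3-dioxolan-4-yl]ethyl]-4-methylideneoxolan-2-yl]-4-{[(4-methoxybenzyl)oxy]methyl}pent-4-en-1-ol | C=C1CO[C@H](/C=C(\CCCO)COCc2ccc(OC)cc2)[C@H]1[C@@H](O[Si](C)(C)C(C)(C)C)C[C@H]1COC(C)(C)O1 | intermediate
23 | (2R,3S)-2-[(1E)-5-chloro-2-{[(4-methoxybenzyl)oxy]methyl}pent-1-en-1-yl]-3-[(1S)-1-[(tert-butyldimethylsilyl)oxy]-2-[(4S)-2,2-dimethyl-1,3-dioxolan-4-yl]ethyl]-4-methylideneoxolane | C=C1CO[C@H](/C=C(\CCCCl)COCc2ccc(OC)cc2)[C@H]1[C@@H](O[Si](C)(C)C(C)(C)C)C[C@H]1COC(C)(C)O1 | intermediate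
24 | (2S,4S)-4-[(tert-butyldimethylsilyl)oxy]-4-[(2R,3S)-2-[(1E)-5-chloro-2-{[(4-methoxybenzyl)oxy]methyl}pent-1-en-1-yl]-4-methylideneoxolan-3-yl]butane-1,2-diol | C=C1CO[C@H](/C=C(\CCCCl)COCc2ccc(OC)cc2)[C@H]1[C@@H](O[Si](C)(C)C(C)(C)C)C[C@H](O)CO | intermediate
25 | (2S,4S)-1,4-bis[(tert-butyldimethylsilyl)oxy]-4-[(2R,3S)-2-[(1E)-5-chloro-2-{[(4-methoxybenzyl)oxy]methyl}pent-1-en-1-yl]-4-methylideneoxolan-3-yl]butan-2-ol | C=C1CO[C@H](/C=C(\CCCCl)COCc2ccc(OC)cc2)[C@H]1[C@@H](O[Si](C)(C)C(C)(C)C)C[C@H](O)CO[Si](C)(C)C(C)(C)C | intermediate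
26 | S-[(2R,4S)-1,4-bis[(tert-butyldimethylsilyl)oxy]-4-[(2R,3S)-2-[(1E)-5-chloro-2-{[(4-methoxybenzyl)oxy]methyl}pent-1-en-1-yl]-4-methylideneoxolan-3-yl]butan-2-yl] ethanethioate | C=C1CO[C@H](/C=C(\CCCCl)COCc2ccc(OC)cc2)[C@H]1[C@@H](O[Si](C)(C)C(C)(C)C)C[C@@H](SC(C)=O)CO[Si](C)(C)C(C)(C)C | intermediate
27 | cesium thiolate from 26, sulfur on C10 (not isolated) | C=C1CO[C@H](/C=C(\CCCCl)COCc2ccc(OC)cc2)[C@H]1[C@@H](O[Si](C)(C)C(C)(C)C)C[C@@H]([S-])CO[Si](C)(C)C(C)(C)C.[Cs+] | intermediate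
28 | eleven-membered cyclic sulfide: ring S–C1–C2–C3–C4=C5–C6–C7–C8–C9–C10 (4E ring-cis; 6R,7S,8S,10R), C4–CH2OPMB, C8–OTBS, C10–CH2OTBS, 3-methylenetetrahydrofuran O–C12H2–C11(=C13H2) fused at C6–C7 | C=C1CO[C@@H]2/C=C(/COCc3ccc(OC)cc3)CCCS[C@@H](CO[Si](C)(C)C(C)(C)C)C[C@H](O[Si](C)(C)C(C)(C)C)[C@@H]12 | intermediate
29 | eleven-membered cyclic sulfone, the S,S-dioxide of 28 (6R,7S,8S,10R) | C=C1CO[C@@H]2/C=C(/COCc3ccc(OC)cc3)CCCS(=O)(=O)[C@@H](CO[Si](C)(C)C(C)(C)C)C[C@H](O[Si](C)(C)C(C)(C)C)[C@@H]12 | intermediate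
30 | C1-bromo derivative of sulfone 29, C1 epimers (not isolated) | C=C1CO[C@@H]2/C=C(/COCc3ccc(OC)cc3)CCC(Br)S(=O)(=O)[C@@H](CO[Si](C)(C)C(C)(C)C)C[C@H](O[Si](C)(C)C(C)(C)C)[C@@H]12 | intermediate
31 | cis-fused thiirane 1,1-dioxide spanning C1–C10 of the ten-membered ring, one of the two cis-fused diastereomers drawn (not isolated) | C=C1CO[C@@H]2/C=C(/COCc3ccc(OC)cc3)CC[C@H]3S(=O)(=O)[C@@]3(CO[Si](C)(C)C(C)(C)C)C[C@H](O[Si](C)(C)C(C)(C)C)[C@@H]12 | intermediate
32 | (1(10)E,4E,6R,7S,8S)-8,14-bis[(tert-butyldimethylsilyl)oxy]-15-[(4-methoxybenzyl)oxy]-6,12-epoxygermacra-1(10),4,11(13)-triene, both ring alkenes ring-cis | C=C1CO[C@@H]2/C=C(/COCc3ccc(OC)cc3)CC/C=C(/CO[Si](C)(C)C(C)(C)C)C[C@H](O[Si](C)(C)C(C)(C)C)[C@@H]12 | intermediate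
33 | (1(10)E,4E,6R,7R,8S)-15-[(4-methoxybenzyl)oxy]-6,12-epoxygermacra-1(10),4,11(13)-triene-8,14-diol | C=C1CO[C@@H]2/C=C(/COCc3ccc(OC)cc3)CC/C=C(/CO)C[C@H](O)[C@@H]12 | intermediate
34 | (4E,1R,6R,7R,8S,10R)-1,10:6,12-diepoxy-15-[(4-methoxybenzyl)oxy]germacra-4,11(13)-diene-8,14-diol | C=C1CO[C@@H]2/C=C(/COCc3ccc(OC)cc3)CC[C@H]3O[C@@]3(CO)C[C@H](O)[C@@H]12 | intermediate
35 | (4E,1R,6R,7R,8S,10R)-8,14-diacetoxy-1,10:6,12-diepoxy-15-[(4-methoxybenzyl)oxy]germacra-4,11(13)-diene | C=C1CO[C@@H]2/C=C(/COCc3ccc(OC)cc3)CC[C@H]3O[C@@]3(COC(C)=O)C[C@H](OC(C)=O)[C@@H]12 | intermediate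
36 | (4E,1R,6R,7R,8S,10R)-8,14-diacetoxy-1,10:6,12-diepoxygermacra-4,11(13)-dien-15-ol | C=C1CO[C@@H]2/C=C(/CO)CC[C@H]3O[C@@]3(COC(C)=O)C[C@H](OC(C)=O)[C@@H]12 | intermediate
37 | (4E,1R,6R,7R,8S,10R)-8,14-diacetoxy-1,10:6,12-diepoxygermacra-4,11(13)-dien-15-al (not isolated) | C=C1CO[C@@H]2/C=C(/C=O)CC[C@H]3O[C@@]3(COC(C)=O)C[C@H](OC(C)=O)[C@@H]12 | intermediate
38 | (4E,1R,6R,7R,8S,10R)-8,14-diacetoxy-1,10-epoxy-15-oxogermacra-4,11(13)-dien-12,6-olide (CNP0211286.1) | C=C1C(=O)O[C@@H]2/C=C(/C=O)CC[C@H]3O[C@@]3(COC(C)=O)C[C@H](OC(C)=O)[C@@H]12 | target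

**Totals**
Total step count: 24. Longest linear sequence: 22 steps (steps 1, 3–5 and 7–24, from compound 1).

**Steps most likely to fail**

Step 19 (ring contraction). What may go wrong: a second bromination at C1, loss of the C14 silyloxy group from the C10 carbanion before bromine transfer, or partial formation of the ring-trans alkene under the heterogeneous one-pot conditions. Fallback: separate halogenation from contraction. Setting out from sulfone 29, kinetic deprotonation at the less hindered C1 methylene with LiN(SiMe3)2 in THF at −78 °C and quenching with C2Cl6 would give the isolated C1-chloro sulfone F1. Treating F1 with KOt-Bu in THF at −78 → 0 °C would then carry out the classical Ramberg–Bäcklund 1,3-elimination and SO2 loss. The C10 carbanion is then formed only when the leaving group is already in place at C1, and the route is rejoined at triene 32.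

Step 17 (eleven-membered ring closure). What may go wrong: intermolecular S-alkylation and oxidative disulfide coupling outrun the slow medium-ring closure, or the thioester is cleaved incompletely before alkylation. Fallback: form both C–S bonds in one operation from a bis-electrophile. Setting out from alcohol 25, mesylation (MsCl, Et3N, CH2Cl2, 0 °C) would give the chloro mesylate F2 with C10 unchanged. Slow addition of F2 to Na2S·9H2O in DMF at 60 °C under high dilution would displace chloride and mesylate in either order, the C10 displacement going with inversion, and return to sulfide 28 without a thioester or free-thiol stage.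

Step 24 (double oxidation). What may go wrong: over-oxidation by the chromium reagent (attack at C6–H, epoxide opening by Lewis-acidic chromium species, degradation of the enal) before the C12 oxidation is complete. Fallback: split the two oxidations and do the C–H oxidation with selenium. Setting out from alcohol 36, MnO2 in CH2Cl2 would give enal 37, now isolated. SeO2 (cat.) with t-BuOOH in CH2Cl2 would hydroxylate the allylic, α-oxy C12 methylene by the ene/[2,3] sequence to the C12 lactol F3 (8,14-diacetoxy-1,10:6,12-diepoxy-12-hydroxy-15-oxogermacra-4,11(13)-diene). MnO2 (or Ag2CO3 on Celite) would then oxidise this allylic lactol to the lactone, returning at target 38.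

**Further compounds**
F1 | step 19 | C1-chloro derivative of cyclic sulfone 29 (C1 epimers) | C=C1CO[C@@H]2/C=C(/COCc3ccc(OC)cc3)CCC(Cl)S(=O)(=O)[C@@H](CO[Si](C)(C)C(C)(C)C)C[C@H](O[Si](C)(C)C(C)(C)C)[C@@H]12
F2 | step 17 | (2S,4S)-1,4-bis[(tert-butyldimethylsilyl)oxy]-4-[(2R,3S)-2-[(1E)-5-chloro-2-{[(4-methoxybenzyl)oxy]methyl}pent-1-en-1-yl]-4-methylideneoxolan-3-yl]butan-2-yl methanesulfonate | C=C1CO[C@H](/C=C(\CCCCl)COCc2ccc(OC)cc2)[C@H]1[C@@H](O[Si](C)(C)C(C)(C)C)C[C@H](OS(C)(=O)=O)CO[Si](C)(C)C(C)(C)C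
F3 | step 24 | (4E,1R,6R,7R,8S,10R)-8,14-diacetoxy-1,10:6,12-diepoxy-12-hydroxy-15-oxogermacra-4,11(13)-diene (C12 lactol, anomers) | C=C1C(O)O[C@@H]2/C=C(/C=O)CC[C@H]3O[C@@]3(COC(C)=O)C[C@H](OC(C)=O)[C@@H]12
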